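Retrosynthetic overview (labdane numbering C1–C20):
1. Endgame adjusts oxidation level only: the C8 ketone becomes the exocyclic methylene after C9 is equilibrated next to it, and the C2 ketone becomes the equatorial alcohol.
2. Key disconnection: C1–C2 and C5–C10 together, by inserting the isopropenyl olefin C10(=C1H2)–C20H3 into the C2–C5 bond of a 2-alkyl-3,3-dimethylcyclobutanone (temporary ring). Ring B closes first (olefin insertion), ring A directly after (acyl–alkyl reductive elimination), in one catalytic event.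
3. Enabling feature: in ring A the run C2(O)–C3H2–C4(CH3)2–C5H is a 3,3-dimethylcyclobutanone minus its C2–C5 bond, C10 carries only CH3 (C20) and CH2 (C1) besides ring carbons, and C5 and C10 are bridged by C6–C9 of ring B. The C5 stereocentre of the four-membered ketone is therefore relayed to the quaternary C10.
4. The cyclisation substrate comes from a C8–C9 carbonyl-ene union of keto aldehyde 7 (C2–C8, C5 from a SAMP-hydrazone alkylation) with dienoate 17 (C1, C9–C16, C20), whose (Z)-acetoxymethyl enoate is made by syn-carbocupration of an ynoate.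

Key step: step 9

Remark: C8 and C9 are created without control in step 7 and are carried as an epimer mixture (the SMILES of 18–25 leave them open), because C8 is oxidised and C9 is equilibrated in step 12. Compounds 1, 3, 8, 13, SAMP and 2-(trimethylsilyl)ethanol are taken as commercial.

Step 1
Reactants: 1 3,3-dimethylcyclobutan-1-one
Product: 2 (2S)-N-(3,3-dimethylcyclobutylidene)-2-(methoxymethyl)pyrrolidin-1-amine
Conditions: SAMP (1.05 equiv), cyclohexane, 60 °C
Reagents that add atoms: (S)-1-amino-2-(methoxymethyl)pyrrolidine (SAMP), COC[C@@H]1CCCN1N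
Why: Hydrazone formation between the unhindered ketone and the primary amino group of the auxiliary should be clean, and the symmetric ketone makes both alpha positions equivalent.

Step 2
Reactants: 2 SAMP hydrazone of 3,3-dimethylcyclobutanone; 3 2-(2-bromoethyl)-1,3-dioxolane
Product: 5 (2S)-N-{(2R)-2-[2-(1,3-dioxolan-2-yl)ethyl]-3,3-dimethylcyclobutylidene}-2-(methoxymethyl)pyrrolidin-1-amine, via lithium azaenolate 4 (not isolated)
Conditions: LiN(iPr)2, THF, 0 °C; then 3, −95 → 25 °C
Reagents that add atoms: none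
Why: In this Enders SAMP-hydrazone alkylation the chelated azaenolate should be attacked by the primary bromide on the face away from the methoxymethylpyrrolidine unit, which by the established sense for cyclic ketones sets C5 as (R).

Step 3
Reactants: 5 alkylated SAMP hydrazone
Product: 7 3-[(1R)-2,2-dimethyl-4-oxocyclobutyl]propanal, via keto acetal 6 (not isolated)
Conditions: sat aq (CO2H)2, Et2O, 25 °C; then 1 M HCl, THF, 0 → 25 °C
Reagents that add atoms: water, O
Why: Two-phase oxalic acid hydrolysis of the hydrazone should release the ketone without enolising C5 (auxiliary recovered), and dilute acid then hydrolyses the dioxolane to the aldehyde (acetal hydrolysis).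

Step 4
Reactants: 8 prop-2-ynoic acid
Product: 9 2-(trimethylsilyl)ethyl prop-2-ynoate
Conditions: 2-(trimethylsilyl)ethanol, DCC, DMAP (5 mol %), CH2Cl2, −20 → 0 °C
Reagents that add atoms: 2-(trimethylsilyl)ethanol, C[Si](C)(C)CCO
Why: Carbodiimide (Steglich) esterification at low temperature should give the fluoride-labile ester while avoiding conjugate addition to the ynoate.

Step 5
Reactants: 9 2-(trimethylsilyl)ethyl prop-2-ynoate
Product: 12 2-(trimethylsilyl)ethyl 4-acetoxybut-2-ynoate, via lithium acetylide 10 (not isolated), via lithium alkoxide 11 (not isolated)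
Conditions: LiN(iPr)2, THF, −78 °C; CH2O gas (from cracked paraformaldehyde), −78 °C; then Ac2O, −78 → 0 °C
Reagents that add atoms: formaldehyde, C=O; acetic anhydride, CC(=O)OC(C)=O
Why: Acetylide 1,2-addition to monomeric formaldehyde followed by acetylation of the alkoxide in the same flask should give the acetate without ever handling the free 4-hydroxy ynoate.

Step 6
Reactants: 13 5-bromo-2-methylpent-2-ene; 12 2-(trimethylsilyl)ethyl 4-acetoxybut-2-ynoate
Product: 17 2-(trimethylsilyl)ethyl (2Z)-3-(acetoxymethyl)-7-methylocta-2,6-dienoate, via Grignard reagent 14 (not isolated), via alkylcopper 15 (not isolated), via alkenylcopper 16 (not isolated)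
Conditions: Mg, THF, 25 °C; CuBr·SMe2, THF, −40 °C; 12, −78 °C; aq NH4Cl at −78 °C
Reagents that add atoms: none
Why: Carbocupration (conjugate addition) of the ynoate is a syn addition and cold protonation keeps the alkenylcopper geometry, so the new chain ends trans to the ester and CH2OAc cis to it (the required Z olefin), while SN2′ loss of acetate should be disfavoured because it would need attack at the ester-bearing alkyne carbon.

Step 7
Reactants: 7 3-[(1R)-2,2-dimethyl-4-oxocyclobutyl]propanal; 17 2-(trimethylsilyl)ethyl (2Z)-3-(acetoxymethyl)-7-methylocta-2,6-dienoate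
Product: 19 2-(trimethylsilyl)ethyl (2Z)-3-(acetoxymethyl)-6-{3-[(1R)-2,2-dimethyl-4-oxocyclobutyl]-1-hydroxypropyl}-7-methylocta-2,7-dienoate (C8/C9 epimer mixture), via aluminium alkoxide 18 (not isolated)
Conditions: Me2AlCl (3.5 equiv), CH2Cl2, −78 → −20 °C; aq NH4Cl
Reagents that add atoms: none
Why: In this Me2AlCl-promoted carbonyl-ene reaction the activated aldehyde carbon C8 should bond to the less substituted carbon C9 of the electron-rich trisubstituted olefin while a methyl hydrogen is transferred, which creates the isopropenyl group (C10=C1) and the C8 carbinol, leaves the ketone and the electron-poor enoate olefin untouched, and sets C8 and C9 without control (none is needed).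

Step 8
Reactants: 19 ene adduct (C8/C9 epimer mixture)
Product: 20 2-(trimethylsilyl)ethyl (2Z)-3-(acetoxymethyl)-6-{3-[(1R)-2,2-dimethyl-4-oxocyclobutyl]-1-[(triethylsilyl)oxy]propyl}-7-methylocta-2,7-dienoate (C8/C9 epimer mixture)
Conditions: Et3SiCl, imidazole, DMF, 0 → 25 °C
Reagents that add atoms: chlorotriethylsilane, CC[Si](Cl)(CC)CC
Why: Silyl ether formation at the secondary C8 hydroxyl should keep O8 from forming a hemiketal with the strained ketone and keeps it distinguishable from O2 later.

Step 9
Reactants: 20 cyclobutanone triethylsilyl ether (C8/C9 epimer mixture)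
Product: 21 2-(trimethylsilyl)ethyl (2Z)-3-(acetoxymethyl)-5-{(4aR,8aR)-5,5,8a-trimethyl-7-oxo-2-[(triethylsilyl)oxy]decahydronaphthalen-1-yl}pent-2-enoate (C8/C9 epimer mixture)
Conditions: [Rh(C2H4)2Cl]2 (5 mol %), DTBM-SEGPHOS (12 mol %, the enantiomer matched to 20, to be found by trying both), AgSbF6 (10 mol %), 1,4-dioxane, 25 → 60 °C
Reagents that add atoms: none
Why: Mechanism: cationic monovalent rhodium adds oxidatively into the strained acyl–alkyl bond C2–C5, the 1,1-disubstituted olefin C10=C1 then inserts into the Rh–C5 bond (C5–C10 formed, rhodium on C1), and C(sp3)–C(acyl) reductive elimination forms C1–C2 and frees the catalyst. The closest known reaction type is the rhodium-catalysed intramolecular cut-and-sew (4+2) coupling of cyclobutanones with alpha-tethered olefins, which delivers trans-fused bicyclic ketones and builds quaternary ring-fusion carbons from 1,1-disubstituted olefins. Ring B closes by 6-exo migratory insertion and ring A by reductive elimination from the seven-membered acyl(alkyl)rhodacycle, so that the four-membered ring is expanded by the two olefin carbons. C5 keeps the (R) configuration fixed in step 2 because oxidative addition and insertion both proceed with retention, and C10 is set by syn addition of C5 and rhodium across the olefin in a chair-like forming ring B with C4 and C1 pseudo-equatorial, which should put the C20 methyl anti to H5 (trans fusion) and make C10 (R), while the C8 and C9 epimers act as spectators. The step needs proximal instead of distal C–C cleavage, insertion instead of decarbonylation or beta-hydride elimination, and trans instead of cis fusion: only the C2–C5 rhodacycle can reach the tethered olefin (the distal one reverts), the cationic catalyst works near room temperature where CO loss is slow, the inserted alkylrhodium has no beta-hydrogen on the quaternary C10, and the electron-poor enoate olefin is remote.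

Step 10
Reactants: 21 decalone (C8/C9 epimer mixture)
Product: 22 2-(trimethylsilyl)ethyl (2Z)-3-(acetoxymethyl)-5-{(4aR,7R,8aR)-7-hydroxy-5,5,8a-trimethyl-2-[(triethylsilyl)oxy]decahydronaphthalen-1-yl}pent-2-enoate (C8/C9 epimer mixture)
Conditions: Shvo complex [(η5-Ph4C4CO)2H]Ru2(CO)4(μ-H) (2 mol %), i-PrOH/toluene 1:4, 80 °C
Reagents that add atoms: none
Why: Reversible ruthenium-catalysed transfer hydrogenation (a Meerwein–Ponndorf–Verley-type equilibration) should lead to the thermodynamic C2 alcohol, the equatorial (2R) epimer that avoids the two syn-axial methyl groups on C4 and C10, while the enoate, the acetate and the silyl ether are left alone.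

Step 11
Reactants: 22 C2 alcohol (C8/C9 epimer mixture)
Product: 24 2-(trimethylsilyl)ethyl (2Z)-3-(acetoxymethyl)-5-{(4aR,7R,8aR)-7-[(tert-butyldimethylsilyl)oxy]-2-hydroxy-5,5,8a-trimethyldecahydronaphthalen-1-yl}pent-2-enoate (C8/C9 epimer mixture), via bis-silyl ether 23 (not isolated)
Conditions: TBSOTf, 2,6-lutidine, CH2Cl2, −78 → 0 °C; then MeOH, CSA, 0 °C
Reagents that add atoms: tert-butyldimethylsilyl trifluoromethanesulfonate, CC(C)(C)[Si](C)(C)OS(=O)(=O)C(F)(F)F
Why: Silyl triflate silylation of O2 followed by acid-catalysed methanolysis should remove only the more labile secondary triethylsilyl ether at O8 (selective silyl ether cleavage).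

Step 12
Reactants: 24 C8 alcohol (C8/C9 epimer mixture)
Product: 26 2-(trimethylsilyl)ethyl (2Z)-3-(acetoxymethyl)-5-{(1S,4aR,7R,8aR)-7-[(tert-butyldimethylsilyl)oxy]-5,5,8a-trimethyl-2-oxodecahydronaphthalen-1-yl}pent-2-enoate, via C9-epimeric ketone 25 (not isolated)
Conditions: Dess–Martin periodinane, NaHCO3, CH2Cl2, 0 → 25 °C; then DBU (0.3 equiv), 25 °C
Reagents that add atoms: none
Why: Dess–Martin oxidation removes the C8 stereocentre and the amidine base should then equilibrate C9 through the enolate to the more stable epimer with the side chain equatorial and cis to the C20 methyl, which is the configuration of the target (thermodynamic epimerisation).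

Step 13
Reactants: 26 C8 ketone
Product: 27 2-(trimethylsilyl)ethyl (2Z)-3-(acetoxymethyl)-5-{(1R,4aR,7R,8aR)-7-[(tert-butyldimethylsilyl)oxy]-5,5,8a-trimethyl-2-methylidenedecahydronaphthalen-1-yl}pent-2-enoate
Conditions: Zn, CH2Br2, TiCl4, THF/CH2Cl2, 0 → 25 °C
Reagents that add atoms: dibromomethane, BrCBr
Why: Takai–Lombardo methylenation is non-basic and selective for ketones, so C8 should be converted into the exocyclic methylene without epimerising C9 or touching the esters.

Step 14
Reactants: 27 protected target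
Product: 28 (2Z)-3-(acetoxymethyl)-5-[(1R,4aR,7R,8aR)-7-hydroxy-5,5,8a-trimethyl-2-methylidenedecahydronaphthalen-1-yl]pent-2-enoic acid
Conditions: TASF (3 equiv), DMF, 0 → 25 °C; aq NaH2PO4 (pH 4) work-up
Reagents that add atoms: none
Why: Fluoride-mediated desilylation should trigger beta-elimination of the 2-(trimethylsilyl)ethyl ester and cleave the silyl ether in one operation under nearly neutral conditions that spare the allylic acetate and the exocyclic olefin.

Compound list
1 | 3,3-dimethylcyclobutan-1-one | CC1(C)CC(=O)C1 | starting material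
2 | (2S)-N-(3,3-dimethylcyclobutylidene)-2-(methoxymethyl)pyrrolidin-1-amine | COC[C@@H]1CCCN1N=C1CC(C)(C)C1 | intermediate
3 | 2-(2-bromoethyl)-1,3-dioxolane | BrCCC1OCCO1 | starting material
4 | lithium azaenolate of 2 | COC[C@@H]1CCCN1N([Li])C1=CC(C)(C)C1 | intermediate
5 | (2S)-N-{(2R)-2-[2-(1,3-dioxolan-2-yl)ethyl]-3,3-dimethylcyclobutylidene}-2-(methoxymethyl)pyrrolidin-1-amine (C=N geometry open) | COC[C@@H]1CCCN1N=C1CC(C)(C)[C@H]1CCC1OCCO1 | intermediate
6 | (2R)-2-[2-(1,3-dioxolan-2-yl)ethyl]-3,3-dimethylcyclobutan-1-one | O=C1CC(C)(C)[C@H]1CCC1OCCO1 | intermediate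
7 | 3-[(1R)-2,2-dimethyl-4-oxocyclobutyl]propanal | O=CCC[C@H]1C(=O)CC1(C)C | intermediate
8 | prop-2-ynoic acid | C#CC(=O)O | starting material
9 | 2-(trimethylsilyl)ethyl prop-2-ynoate | C#CC(=O)OCC[Si](C)(C)C | intermediate
10 | lithium acetylide of 9 | [Li]C#CC(=O)OCC[Si](C)(C)C | intermediate
11 | lithium 4-oxo-4-[2-(trimethylsilyl)ethoxy]but-2-yn-1-olate | [Li]OCC#CC(=O)OCC[Si](C)(C)C | intermediate
12 | 2-(trimethylsilyl)ethyl 4-acetoxybut-2-ynoate | CC(=O)OCC#CC(=O)OCC[Si](C)(C)C | intermediate
13 | 5-bromo-2-methylpent-2-ene | CC(C)=CCCBr | starting material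
14 | (4-methylpent-3-en-1-yl)magnesium bromide | CC(C)=CCC[Mg]Br | intermediate
15 | (4-methylpent-3-en-1-yl)copper (MgBr2 complex) | CC(C)=CCC[Cu] | intermediate
16 | 2-(trimethylsilyl)ethyl (2E)-3-(acetoxymethyl)-2-cuprio-7-methylocta-2,6-dienoate | CC(C)=CCC/C(COC(C)=O)=C(\[Cu])C(=O)OCC[Si](C)(C)C | intermediate
17 | 2-(trimethylsilyl)ethyl (2Z)-3-(acetoxymethyl)-7-methylocta-2,6-dienoate | CC(C)=CCC/C(COC(C)=O)=C/C(=O)OCC[Si](C)(C)C | intermediate
18 | chloro(methyl)aluminium alkoxide of 19 (C8/C9 epimer mixture) | C[Al](Cl)OC(CC[C@H]1C(=O)CC1(C)C)C(CC/C(COC(C)=O)=C/C(=O)OCC[Si](C)(C)C)C(C)=C | intermediate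
19 | 2-(trimethylsilyl)ethyl (2Z)-3-(acetoxymethyl)-6-{3-[(1R)-2,2-dimethyl-4-oxocyclobutyl]-1-hydroxypropyl}-7-methylocta-2,7-dienoate (C8/C9 epimer mixture) | OC(CC[C@H]1C(=O)CC1(C)C)C(CC/C(COC(C)=O)=C/C(=O)OCC[Si](C)(C)C)C(C)=C | intermediate
20 | 2-(trimethylsilyl)ethyl (2Z)-3-(acetoxymethyl)-6-{3-[(1R)-2,2-dimethyl-4-oxocyclobutyl]-1-[(triethylsilyl)oxy]propyl}-7-methylocta-2,7-dienoate (C8/C9 epimer mixture) | CC[Si](CC)(CC)OC(CC[C@H]1C(=O)CC1(C)C)C(CC/C(COC(C)=O)=C/C(=O)OCC[Si](C)(C)C)C(C)=C | intermediate
21 | 2-(trimethylsilyl)ethyl (2Z)-3-(acetoxymethyl)-5-{(4aR,8aR)-5,5,8a-trimethyl-7-oxo-2-[(triethylsilyl)oxy]decahydronaphthalen-1-yl}pent-2-enoate (C8/C9 epimer mixture) | CC[Si](CC)(CC)OC1CC[C@@H]2C(C)(C)CC(=O)C[C@@]2(C)C1CC/C(COC(C)=O)=C/C(=O)OCC[Si](C)(C)C | intermediate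
22 | 2-(trimethylsilyl)ethyl (2Z)-3-(acetoxymethyl)-5-{(4aR,7R,8aR)-7-hydroxy-5,5,8a-trimethyl-2-[(triethylsilyl)oxy]decahydronaphthalen-1-yl}pent-2-enoate (C8/C9 epimer mixture) | CC[Si](CC)(CC)OC1CC[C@@H]2C(C)(C)C[C@@H](O)C[C@@]2(C)C1CC/C(COC(C)=O)=C/C(=O)OCC[Si](C)(C)C | intermediate
23 | 2-(trimethylsilyl)ethyl (2Z)-3-(acetoxymethyl)-5-{(4aR,7R,8aR)-7-[(tert-butyldimethylsilyl)oxy]-5,5,8a-trimethyl-2-[(triethylsilyl)oxy]decahydronaphthalen-1-yl}pent-2-enoate (C8/C9 epimer mixture) | CC[Si](CC)(CC)OC1CC[C@@H]2C(C)(C)C[C@@H](O[Si](C)(C)C(C)(C)C)C[C@@]2(C)C1CC/C(COC(C)=O)=C/C(=O)OCC[Si](C)(C)C | intermediate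
24 | 2-(trimethylsilyl)ethyl (2Z)-3-(acetoxymethyl)-5-{(4aR,7R,8aR)-7-[(tert-butyldimethylsilyl)oxy]-2-hydroxy-5,5,8a-trimethyldecahydronaphthalen-1-yl}pent-2-enoate (C8/C9 epimer mixture) | OC1CC[C@@H]2C(C)(C)C[C@@H](O[Si](C)(C)C(C)(C)C)C[C@@]2(C)C1CC/C(COC(C)=O)=C/C(=O)OCC[Si](C)(C)C | intermediate
25 | 2-(trimethylsilyl)ethyl (2Z)-3-(acetoxymethyl)-5-{(4aR,7R,8aR)-7-[(tert-butyldimethylsilyl)oxy]-5,5,8a-trimethyl-2-oxodecahydronaphthalen-1-yl}pent-2-enoate (C9 epimer mixture) | O=C1CC[C@@H]2C(C)(C)C[C@@H](O[Si](C)(C)C(C)(C)C)C[C@@]2(C)C1CC/C(COC(C)=O)=C/C(=O)OCC[Si](C)(C)C | intermediate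
26 | 2-(trimethylsilyl)ethyl (2Z)-3-(acetoxymethyl)-5-{(1S,4aR,7R,8aR)-7-[(tert-butyldimethylsilyl)oxy]-5,5,8a-trimethyl-2-oxodecahydronaphthalen-1-yl}pent-2-enoate | O=C1CC[C@@H]2C(C)(C)C[C@@H](O[Si](C)(C)C(C)(C)C)C[C@@]2(C)[C@@H]1CC/C(COC(C)=O)=C/C(=O)OCC[Si](C)(C)C | intermediate
27 | 2-(trimethylsilyl)ethyl (2Z)-3-(acetoxymethyl)-5-{(1R,4aR,7R,8aR)-7-[(tert-butyldimethylsilyl)oxy]-5,5,8a-trimethyl-2-methylidenedecahydronaphthalen-1-yl}pent-2-enoate | C=C1CC[C@@H]2C(C)(C)C[C@@H](O[Si](C)(C)C(C)(C)C)C[C@@]2(C)[C@@H]1CC/C(COC(C)=O)=C/C(=O)OCC[Si](C)(C)C | intermediate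
28 | (2Z)-3-(acetoxymethyl)-5-[(1R,4aR,7R,8aR)-7-hydroxy-5,5,8a-trimethyl-2-methylidenedecahydronaphthalen-1-yl]pent-2-enoic acid | C=C1CC[C@@H]2C(C)(C)C[C@@H](O)C[C@@]2(C)[C@@H]1CC/C(=C/C(=O)O)COC(C)=O | target

Total step count: 14. Longest linear sequence: 11 steps (steps 1–3 and 7–14 from 1; the branch from 8 through steps 4–6 and 7–14 is equally long).

Steps most likely to fail

Step 9. Oxidative addition into the C2–C5 bond may be slowed by the flanking quaternary C4, so that decarbonylation of the rhodacycle or beta-hydride elimination towards C6 overtakes olefin insertion, or insertion may proceed with poor trans/cis control of the ring fusion. The fallback sets out from 20 and comes back at 21. It changes the mode of C–C cleavage from direct oxidative addition at a cationic metal to chelation-assisted cleavage through a temporary directing group, a known mode for cyclobutanone–olefin couplings that suppresses CO loss. Compound 20 is condensed in the flask with 2-amino-3-methylpyridine to the N-(3-methylpyridin-2-yl) ketimine F1. Neutral [Rh(C2H4)2Cl]2 with P(3,5-(CF3)2C6H3)3 in 1,4-dioxane at 130 °C is then guided by the pyridine nitrogen into the C2–C5 bond. Olefin insertion and reductive elimination give the decalone ketimine F2, which aqueous work-up hydrolyses to 21.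

Step 7. The ester, acetate and ketone oxygens may sequester Me2AlCl so that the aldehyde is not activated, or the developing cation at C10 may be captured by chloride instead of losing a proton. The fallback sets out from 17 and comes back at 19. It replaces the ene reaction by a Barbier allylation. Allylic oxidation of the (E)-methyl group of 17 (SeO2 catalytic, t-BuOOH, CH2Cl2) gives the allylic alcohol F3, and CBr4/PPh3 converts it into the allylic bromide F4. In powder in THF/H2O then couples F4 with aldehyde 7 through the gamma carbon (C9), selectively at the aldehyde, to give 19.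

Step 2. SN2 attack by the azaenolate carbon next to the quaternary C4 may be slow, so that elimination of HBr from 3 and proton exchange erode conversion and facial control. The fallback sets out from 2 and comes back at 7. It uses a conjugate addition instead of an alkylation. Azaenolate 4 is added to methyl acrylate (THF, −78 °C) to give the ester hydrazone F5 with the same facial sense. i-Bu2AlH at −78 °C reduces the ester to the aldehyde hydrazone F6, and aqueous oxalic acid releases 7.

Further compounds
F1 | step 9 | N-(3-methylpyridin-2-yl) ketimine of 20 | Cc1cccnc1N=C1CC(C)(C)[C@H]1CCC(O[Si](CC)(CC)CC)C(CC/C(COC(C)=O)=C/C(=O)OCC[Si](C)(C)C)C(C)=C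
F2 | step 9 | N-(3-methylpyridin-2-yl) ketimine of 21 | CC[Si](CC)(CC)OC1CC[C@@H]2C(C)(C)CC(=Nc3ncccc3C)C[C@@]2(C)C1CC/C(COC(C)=O)=C/C(=O)OCC[Si](C)(C)C
F3 | step 7 | 2-(trimethylsilyl)ethyl (2Z,6E)-3-(acetoxymethyl)-8-hydroxy-7-methylocta-2,6-dienoate | OC/C(C)=C/CC/C(COC(C)=O)=C/C(=O)OCC[Si](C)(C)C
F4 | step 7 | 2-(trimethylsilyl)ethyl (2Z,6E)-3-(acetoxymethyl)-8-bromo-7-methylocta-2,6-dienoate | BrC/C(C)=C/CC/C(COC(C)=O)=C/C(=O)OCC[Si](C)(C)C
F5 | step 2 | methyl 3-[(1R)-2,2-dimethyl-4-{[(2S)-2-(methoxymethyl)pyrrolidin-1-yl]imino}cyclobutyl]propanoate | COC[C@@H]1CCCN1N=C1CC(C)(C)[C@H]1CCC(=O)OC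
F6 | step 2 | 3-[(1R)-2,2-dimethyl-4-{[(2S)-2-(methoxymethyl)pyrrolidin-1-yl]imino}cyclobutyl]propanal | COC[C@@H]1CCCN1N=C1CC(C)(C)[C@H]1CCC=O
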